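**Retrosynthetic overview**
- The target comes from one global hydrogenation/hydrogenolysis of a fully assembled diaryl ether. In that precursor the left CH2CH2 is an (E)-stilbene, both free phenols are benzyl ethers, and the right CH2CH2/CO2H pair is masked as a 3-aryl-3,4-dihydroisocoumarin (benzylic δ-lactone).
- Key disconnection: the diaryl ether C(aryl)–O bond, made late and convergently from a stilbene phenol (ring B–OH) and a lactone-bearing aryl bromide (ring C–Br).
- The stilbene phenol comes from a Heck reaction of 3-bromo-5-methoxyphenol with 4-(benzyloxy)styrene.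
- The lactone bromide comes from lateral lithiation of O-benzylated methyl 2-hydroxy-4-methoxy-6-methylbenzoate, aldol addition to 4-bromobenzaldehyde and lactonisation.
- Ring order: all four benzene rings are bought. The only ring formed is the temporary δ-lactone (step 2), which is opened reductively in step 5.

Assumption: the target has no stereocentre, so no enantiocontrol is needed (the racemic lactone carbon of 6, 7 and 12 becomes CH2 in step 5); 1, 2, 4, 8 and 9 are taken as catalogue chemicals.

**Step 1**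
Reactants: 1 methyl 2-hydroxy-4-methoxy-6-methylbenzoate; 2 benzyl bromide
Product: 3 methyl 2-(benzyloxy)-4-methoxy-6-methylbenzoate
Conditions: K2CO3 (1.5 equiv), TBAI (5 mol%), DMF, 60 °C
Reagents that add atoms: benzyl bromide (compound 2), BrCc1ccccc1
Why: Williamson O-benzylation (SN2) of the only phenol; it removes the acidic OH so that the toluate can be lithiated cleanly, and the hindered ester is inert to carbonate.

**Step 2**
Reactants: 3 methyl 2-(benzyloxy)-4-methoxy-6-methylbenzoate; 4 4-bromobenzaldehyde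
Product: 7 rac-8-(benzyloxy)-3-(4-bromophenyl)-6-methoxy-3,4-dihydro-1H-isochromen-1-one, via benzylic lithio-toluate 5 (not isolated), via lithium alkoxide aldol adduct 6 (not isolated)
Conditions: LDA (1.1 equiv), THF, −78 °C, 30 min; then 4, −78 → 0 °C; 1 M HCl work-up
Reagents that add atoms: none
Why: Lateral (benzylic) lithiation of the o-toluate gives a dienolate that adds to the aldehyde (vinylogous aldol), and the alkoxide closes onto the ortho methyl ester to give the dihydroisocoumarin; LDA at −78 °C leaves Ar–Br alone, and the new C3 stereocentre forms racemic and is erased in step 5.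

**Step 3**
Reactants: 8 3-bromo-5-methoxyphenol; 9 4-(benzyloxy)styrene
Product: 10 (E)-3-{2-[4-(benzyloxy)phenyl]ethenyl}-5-methoxyphenol
Conditions: Pd(OAc)2 (2 mol%), P(o-tol)3 (6 mol%), NaOAc (2 equiv), DMA, 120 °C
Reagents that add atoms: none
Why: Mizoroki–Heck arylation of the styrene with syn β-hydride elimination gives the (E)-stilbene; acetate is too weak a base to turn the phenol into a deactivating phenoxide, and no stereocentre is formed.

**Step 4**
Reactants: 10 (E)-3-{2-[4-(benzyloxy)phenyl]ethenyl}-5-methoxyphenol; 7 rac-8-(benzyloxy)-3-(4-bromophenyl)-6-methoxy-3,4-dihydro-1H-isochromen-1-one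
Product: 12 rac-8-(benzyloxy)-3-[4-(3-{(E)-2-[4-(benzyloxy)phenyl]ethenyl}-5-methoxyphenoxy)phenyl]-6-methoxy-3,4-dihydro-1H-isochromen-1-one, via sodium phenoxide 11 (not isolated)
Conditions: 10 (1.2 equiv), NaOTMS (1.25 equiv), CuI (5 mol%), hindered N1,N2-diarylbenzene-1,2-diamine ligand (10 mol%), DMSO, 25 °C, 15 min; then 7 (1.0 equiv), 25–40 °C, 24 h
Reagents that add atoms: none
Why: Proposed new method: a room-temperature Ullmann-type diaryl ether synthesis in which the phenol is delivered as its pre-formed sodium salt 11 to Cu(I) bearing a deprotonated (anionic) N1,N2-diarylbenzene-1,2-diamine ligand; the resulting cuprate [L·Cu–OAr]⁻ should be electron-rich enough to add the unactivated Ar–Br bond of 7 oxidatively at 25–40 °C, and the Cu(III)(aryl)(aryloxide) then collapses by C–O reductive elimination; because no carbonate/alkoxide base and no heat are present, the enolisable benzylic lactone should escape E1cB opening and acyl transfer, and the stilbene and benzyl ethers are spectators; no stereocentre is formed; the closest known chemistry is the room-temperature Cu/anionic-diamine amination and aliphatic-alcohol arylation of aryl bromides and the classical 90–130 °C Cu-catalysed Ullmann diaryl ether coupling, and to my knowledge neither has been shown for phenoxide nucleophiles with base-labile lactone-bearing bromides under base-free ambient conditions.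

**Step 5**
Reactants: 12 rac-8-(benzyloxy)-3-[4-(3-{(E)-2-[4-(benzyloxy)phenyl]ethenyl}-5-methoxyphenoxy)phenyl]-6-methoxy-3,4-dihydro-1H-isochromen-1-one
Product: 13 2-hydroxy-6-[2-(4-{3-[2-(4-hydroxyphenyl)ethyl]-5-methoxyphenoxy}phenyl)ethyl]-4-methoxybenzoic acid (CNP0188714.0)
Conditions: H2 (4 bar), 10% Pd/C, EtOAc–MeOH (1:1), AcOH (5 vol%), 40 °C; work-up below 40 °C
Reagents that add atoms: none
Why: Heterogeneous hydrogenation/hydrogenolysis saturates the stilbene, cleaves both benzyl ethers and cleaves the benzylic lactone C–O bond (the classical dihydroisocoumarin → bibenzyl-2-carboxylic acid opening), releasing the salicylic acid and turning the only stereocentre into CH2; aryl methyl ethers and the diaryl ether are inert.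

**Compound list**
1 | methyl 2-hydroxy-4-methoxy-6-methylbenzoate | COC(=O)c1c(C)cc(OC)cc1O | starting material
2 | benzyl bromide | BrCc1ccccc1 | starting material
3 | methyl 2-(benzyloxy)-4-methoxy-6-methylbenzoate | COC(=O)c1c(C)cc(OC)cc1OCc1ccccc1 | intermediate
4 | 4-bromobenzaldehyde | O=Cc1ccc(Br)cc1 | starting material
5 | methyl 2-(benzyloxy)-6-(lithiomethyl)-4-methoxybenzoate (benzylic lithio-toluate) | [Li]Cc1cc(OC)cc(OCc2ccccc2)c1C(=O)OC | intermediate
6 | lithium 2-[3-(benzyloxy)-5-methoxy-2-(methoxycarbonyl)phenyl]-1-(4-bromophenyl)ethan-1-olate (racemic) | [Li+].[O-]C(Cc1cc(OC)cc(OCc2ccccc2)c1C(=O)OC)c1ccc(Br)cc1 | intermediate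
7 | rac-8-(benzyloxy)-3-(4-bromophenyl)-6-methoxy-3,4-dihydro-1H-isochromen-1-one | O=C1OC(c2ccc(Br)cc2)Cc2cc(OC)cc(OCc3ccccc3)c21 | intermediate
8 | 3-bromo-5-methoxyphenol | COc1cc(O)cc(Br)c1 | starting material
9 | 4-(benzyloxy)styrene | C=Cc1ccc(OCc2ccccc2)cc1 | starting material
10 | (E)-3-{2-[4-(benzyloxy)phenyl]ethenyl}-5-methoxyphenol | COc1cc(O)cc(/C=C/c2ccc(OCc3ccccc3)cc2)c1 | intermediate
11 | sodium (E)-3-{2-[4-(benzyloxy)phenyl]ethenyl}-5-methoxyphenolate | [Na+].[O-]c1cc(OC)cc(/C=C/c2ccc(OCc3ccccc3)cc2)c1 | intermediate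
12 | rac-8-(benzyloxy)-3-[4-(3-{(E)-2-[4-(benzyloxy)phenyl]ethenyl}-5-methoxyphenoxy)phenyl]-6-methoxy-3,4-dihydro-1H-isochromen-1-one | COc1cc(Oc2ccc(C3Cc4cc(OC)cc(OCc5ccccc5)c4C(=O)O3)cc2)cc(/C=C/c2ccc(OCc3ccccc3)cc2)c1 | intermediate
13 | 2-hydroxy-6-[2-(4-{3-[2-(4-hydroxyphenyl)ethyl]-5-methoxyphenoxy}phenyl)ethyl]-4-methoxybenzoic acid | COc1cc(CCc2ccc(O)cc2)cc(Oc2ccc(CCc3cc(OC)cc(O)c3C(=O)O)cc2)c1 | target

**Totals**
Total step count: 5. Longest linear sequence: 4 (steps 1 → 2 → 4 → 5; step 3 runs in parallel).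

**Three steps most likely to fail**

Step 4 (the proposed new coupling). The weakly donating phenoxide may make oxidative addition slow, so that ligand N-arylation or hydrodebromination of 7 wins. The fallback uses only known chemistry and makes the C–O bond before the lactone exists. It sets out from 10: SNAr with 4-fluorobenzaldehyde (K2CO3, DMF, 100 °C) gives 4-{3-[(E)-2-(4-benzyloxyphenyl)ethenyl]-5-methoxyphenoxy}benzaldehyde F1. The lithio-toluate 5 (from 3, LDA, THF, −78 °C) is then added to F1 to give the lithium alkoxide aldol adduct F2, which lactonises on warming to 0 °C. This comes back to the route at 12.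

Step 5 (global hydrogenation). Alkene reduction and debenzylation are fast, but hydrogenolysis of the lactone C–O bond may lag and leave the saturated, debenzylated lactone. The fallback removes the lactone by elimination instead of hydrogenolysis. It sets out from 12: t-BuOK (2.2 equiv) in DMSO at 25 °C opens the lactone by E1cB, and acidification gives 2-(benzyloxy)-6-[(E)-2-(4-{3-[(E)-2-(4-benzyloxyphenyl)ethenyl]-5-methoxyphenoxy}phenyl)ethenyl]-4-methoxybenzoic acid F3. Hydrogenation of F3 (H2 1 atm, Pd/C, EtOAc–MeOH) then needs only alkene saturation and O-debenzylation and comes back to the route at 13.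

Step 2 (lateral lithiation/aldol/lactonisation). The aldol addition can be reversible, lactonisation can be incomplete (hydroxy ester/lactone mixtures), and the toluate can self-condense. The fallback forms the CH2–CH2 bond by SN2 alkylation at the saturated oxidation level, with no lactone. It sets out from 3: LDA (THF, −78 °C), then 4-bromobenzyl bromide, gives methyl 2-(benzyloxy)-6-[2-(4-bromophenyl)ethyl]-4-methoxybenzoate F4. A classical Ullmann coupling of F4 with 10 (CuI, N,N-dimethylglycine, Cs2CO3, dioxane, 90 °C; no base-labile lactone present) gives methyl 2-(benzyloxy)-6-[2-(4-{3-[(E)-2-(4-benzyloxyphenyl)ethenyl]-5-methoxyphenoxy}phenyl)ethyl]-4-methoxybenzoate F5. Hydrogenation (H2, Pd/C) gives methyl 2-hydroxy-6-[2-(4-{3-[2-(4-hydroxyphenyl)ethyl]-5-methoxyphenoxy}phenyl)ethyl]-4-methoxybenzoate F6. Saponification (KOH, DMSO–H2O, 80 °C, then cold acidification) comes back to the route at 13.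

**Further compounds**
F1 | step 4 | 4-{3-[(E)-2-(4-benzyloxyphenyl)ethenyl]-5-methoxyphenoxy}benzaldehyde | COc1cc(Oc2ccc(C=O)cc2)cc(/C=C/c2ccc(OCc3ccccc3)cc2)c1
F2 | step 4 | lithium 2-[3-(benzyloxy)-5-methoxy-2-(methoxycarbonyl)phenyl]-1-[4-(3-{(E)-2-[4-(benzyloxy)phenyl]ethenyl}-5-methoxyphenoxy)phenyl]ethan-1-olate (racemic) | [Li+].[O-]C(Cc1cc(OC)cc(OCc2ccccc2)c1C(=O)OC)c1ccc(Oc2cc(OC)cc(/C=C/c3ccc(OCc4ccccc4)cc3)c2)cc1
F3 | step 5 | 2-(benzyloxy)-6-[(E)-2-(4-{3-[(E)-2-(4-benzyloxyphenyl)ethenyl]-5-methoxyphenoxy}phenyl)ethenyl]-4-methoxybenzoic acid | COc1cc(Oc2ccc(/C=C/c3cc(OC)cc(OCc4ccccc4)c3C(=O)O)cc2)cc(/C=C/c2ccc(OCc3ccccc3)cc2)c1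
F4 | step 2 | methyl 2-(benzyloxy)-6-[2-(4-bromophenyl)ethyl]-4-methoxybenzoate | COC(=O)c1c(CCc2ccc(Br)cc2)cc(OC)cc1OCc1ccccc1
F5 | step 2 | methyl 2-(benzyloxy)-6-[2-(4-{3-[(E)-2-(4-benzyloxyphenyl)ethenyl]-5-methoxyphenoxy}phenyl)ethyl]-4-methoxybenzoate | COC(=O)c1c(CCc2ccc(Oc3cc(OC)cc(/C=C/c4ccc(OCc5ccccc5)cc4)c3)cc2)cc(OC)cc1OCc1ccccc1
F6 | step 2 | methyl 2-hydroxy-6-[2-(4-{3-[2-(4-hydroxyphenyl)ethyl]-5-methoxyphenoxy}phenyl)ethyl]-4-methoxybenzoate | COC(=O)c1c(CCc2ccc(Oc3cc(OC)cc(CCc4ccc(O)cc4)c3)cc2)cc(OC)cc1O
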